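**Retrosynthetic overview**
1. The ester C10–O bond is cut last: the acid opens a spiro-epoxy alcohol at its CH2, and the epoxide comes from an OH-directed epoxidation of a C8=C10 methylidene on the bicyclic lactone.
2. The bicyclic lactone is cut back to a nine-membered lactone. C5 carries the allyl unit C3H2–C4(=C11H2) and sits next to C9, the α-carbon of the lactone carbonyl C1, on the same face; C5–C9 plus the exocyclic C4=C11 is therefore the retron of an ester-enolate Claisen shift, and C3/C11 are two equivalent allylic CH2 groups, one leaving the old ring oxygen and one taking the new one.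
3. The nine-membered lactone comes from methyl 4-oxobutanoate by α-methylenation, asymmetric allylation (C7), cross-metathesis with a symmetrical bis-allylic diacetate, and lactonization onto the arm cis to the chain.
4. The acid comes from (R)-pulegone: C4 is taken from the pool, C1/C5 are set by hydrogenating a fused butenolide, the seven-membered ring is closed by metathesis, and the diene acid is made by dienyl triflate carbonylation.
5. Ring order: nine-membered lactone, then cyclopentane and δ-lactone in one operation; for the acid, cyclopentane, temporary γ-lactone, then cycloheptene.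

Key step: step 8

Remark on numbering: locants in the text are iridoid numbers for the lactone part (C1 lactone C=O, O2, C3 OCH2, C4=C11, C5/C9 ring fusion, C6, C7 CHOH, C8 with C10H2O) and guaiane numbers for the acid part (C1/C5 ring fusion, C4 CHMe, C7 with isopropyl, C10 with C14 carboxyl).

**Step 1**
Reactants: 1 methyl 4-oxobutanoate
Product: 2 methyl 3-formylbut-3-enoate
Conditions: 37% aq. HCHO, pyrrolidine (10 mol %), EtCO2H (10 mol %), iPrOH, 45 °C
Reagents that add atoms: formaldehyde, C=O
Why: Amine-catalysed Mannich condensation–elimination (aldehyde α-methylenation) acts only at the aldehyde α-carbon, so the ester CH2 is untouched and no stereocenter arises.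

**Step 2**
Reactants: 2 methyl 3-formylbut-3-enoate
Product: 4 methyl (4S)-4-hydroxy-3-methylidenehept-6-enoate, via borinate ester 3 (not isolated)
Conditions: (−)-Ipc2BOMe (from (+)-α-pinene), CH2=CHCH2MgBr, Et2O, −78 °C to rt; then 2, −78 °C; then 30% H2O2, pH 7 buffer, MeOH, 0 °C
Reagents that add atoms: allylmagnesium bromide, C=CC[Mg]Br
Why: Brown allylboration through a closed chair transition state should add allyl to the Si face (same sense as for benzaldehyde with this reagent), setting C7 as S; the ester is inert to the allylborane at −78 °C.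

**Step 3**
Reactants: 4 methyl (4S)-4-hydroxy-3-methylidenehept-6-enoate
Product: 5 methyl (4S)-4-[(tert-butyldimethylsilyl)oxy]-3-methylidenehept-6-enoate
Conditions: TBSCl, imidazole, DMF, 0 °C to rt
Reagents that add atoms: tert-butyldimethylsilyl chloride, CC(C)(C)[Si](C)(C)Cl
Why: Standard silylation, done at once because the free γ-hydroxy ester can lactonize; the stereocenter is not touched.

**Step 4**
Reactants: 5 methyl (4S)-4-[(tert-butyldimethylsilyl)oxy]-3-methylidenehept-6-enoate; 6 2-methylidenepropane-1,3-diyl diacetate (4 equiv)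
Product: 7 methyl (4S)-8-acetoxy-7-(acetoxymethyl)-4-[(tert-butyldimethylsilyl)oxy]-3-methylideneoct-6-enoate
Conditions: second-generation Hoveyda–Grubbs catalyst (5 mol %), CH2Cl2, 40 °C
Reagents that add atoms: none
Why: Cross-metathesis of the terminal alkene with an excess of a symmetrical 1,1-disubstituted alkene gives the trisubstituted alkene with no E/Z question; the hindered C8 methylidene is a poor partner and should remain.

**Step 5**
Reactants: 7 methyl (4S)-8-acetoxy-7-(acetoxymethyl)-4-[(tert-butyldimethylsilyl)oxy]-3-methylideneoct-6-enoate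
Product: 8 (4S)-4-[(tert-butyldimethylsilyl)oxy]-8-hydroxy-7-(hydroxymethyl)-3-methylideneoct-6-enoic acid
Conditions: LiOH, THF/MeOH/H2O, 0 °C to rt; then 1 M HCl to pH 4
Reagents that add atoms: lithium hydroxide, [Li+].[OH-]
Why: Saponification of the methyl ester and both acetates; the carboxylate resists conjugation of the β,γ-alkene and the silyl ether is stable to cold LiOH.

**Step 6**
Reactants: 8 (4S)-4-[(tert-butyldimethylsilyl)oxy]-8-hydroxy-7-(hydroxymethyl)-3-methylideneoct-6-enoic acid
Product: 9 (5S,7Z)-5-[(tert-butyldimethylsilyl)oxy]-8-(hydroxymethyl)-4-methylidene-1-oxacyclonon-7-en-2-one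
Conditions: 2-methyl-6-nitrobenzoic anhydride, DMAP, Et3N, CH2Cl2, rt, slow addition, 1 mM
Reagents that add atoms: none
Why: Shiina macrolactonization under high dilution; only the hydroxymethyl arm cis to the chain can close a nine-membered ring with a cis ring alkene, so the two arms are told apart without protection, and α-protonation of any ketene or dienolate returns the deconjugated ester.

**Step 7**
Reactants: 9 (5S,7Z)-5-[(tert-butyldimethylsilyl)oxy]-8-(hydroxymethyl)-4-methylidene-1-oxacyclonon-7-en-2-one
Product: 10 (5S,7E)-5-[(tert-butyldimethylsilyl)oxy]-8-(chloromethyl)-4-methylidene-1-oxacyclonon-7-en-2-one (same alkene geometry as 9)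
Conditions: PPh3, N-chlorosuccinimide, CH2Cl2, 0 °C
Reagents that add atoms: N-chlorosuccinimide, O=C1CCC(=O)N1Cl
Why: Appel-type chlorination of the primary allylic alcohol by SN2 without allylic shift under neutral conditions that spare the lactone and the silyl ether.

**Step 8**
Reactants: 10 (5S,7E)-5-[(tert-butyldimethylsilyl)oxy]-8-(chloromethyl)-4-methylidene-1-oxacyclonon-7-en-2-one
Product: 13 (4aR,6S,7aR)-6-hydroxy-4,7-dimethylidenehexahydrocyclopenta[c]pyran-1(3H)-one, via silyl ketene acetal 11 (not isolated), via silyl ester 12 (not isolated)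
Conditions: LiN(SiMe3)2, TBSCl, DMPU, THF, −78 °C; then PhMe, 90 °C; then Bu4NF (1.1 equiv), THF, 0 °C to rt; then Bu4NF/AcOH (2 equiv), rt
Reagents that add atoms: none
Why: LiN(SiMe3)2 removes the C9 proton of 10 (α to the lactone carbonyl and allylic to C8=C10, the only acidic site) and TBSCl traps the enolate as ketene acetal 11, which on heating undergoes an Ireland–Claisen [3,3] shift across the ring (C9=C1–O2 with C11–C4=C5), the closest known type being the enolate-Claisen ring contraction of unsaturated medium-ring lactones to cis-2-alkenylcycloalkanecarboxylic acids. The cyclopentane is thus closed by transannular C5–C9 bond formation with contraction of the nine-membered ring by four atoms, the old ring OCH2 becoming the exocyclic methylidene C11. Fluoride then frees the carboxylate of 12, which closes the δ-lactone by 6-exo-tet SN2 displacement of chloride at C3, the allylic CH2 that was exocyclic in 10. C5 and C9 are set cis because the short tether allows only a boat-like transition state. Their configuration relative to C7 should follow from the C7 envelope flap tilting away from the pericyclic array with the bulky silyloxy group pseudo-equatorial, which places it cis to both new ring bonds (the usual 1,3-cis preference of five-ring closures); the other facial isomer would be a separable diastereomer, so enantiopurity is not at stake. The step needs O-silylation before any enolate side reaction (TBSCl is present during deprotonation) and lactonization before the C7 alkoxide is unmasked (the fluoride is staged: the silyl ester cleaves at once, the silyl ether only with the second, buffered portion).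

**Step 9**
Reactants: 13 (4aR,6S,7aR)-6-hydroxy-4,7-dimethylidenehexahydrocyclopenta[c]pyran-1(3H)-one
Product: 14 (4aR,6S,7S,7aR)-6-hydroxy-4-methylidenehexahydro-1H-spiro[cyclopenta[c]pyran-7,2'-oxiran]-1-one
Conditions: VO(acac)2 (5 mol %), tBuOOH, CH2Cl2, 0 °C to rt
Reagents that add atoms: tert-butyl hydroperoxide, CC(C)(C)OO
Why: Vanadium-catalysed hydroxyl-directed epoxidation delivers oxygen syn to the 7-OH, onto the α-face of C8 against the steric bias of the bicycle, setting C8 as S and leaving the C4=C11 alkene, which has no directing hydroxyl.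

**Step 10**
Reactants: 15 (R)-(+)-pulegone
Product: 17 methyl (1S,5R)-5-methyl-2-(propan-2-ylidene)cyclopentane-1-carboxylate (methyl pulegenate; trans isomer drawn and C1 epimers both go on), via pulegone dibromide 16 (not isolated)
Conditions: Br2, NaHCO3, Et2O, −10 °C; then NaOMe, MeOH, reflux
Reagents that add atoms: sodium methoxide, [Na+].[O-]C
Why: Bromination of the enone followed by Favorskii ring contraction with methoxide and loss of the second bromide; the methyl-bearing center is not involved and stays R.

**Step 11**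
Reactants: 17 methyl (1S,5R)-5-methyl-2-(propan-2-ylidene)cyclopentane-1-carboxylate
Product: 19 methyl (1S,5R)-5-methyl-2-oxocyclopentane-1-carboxylate (C1 labile), via ozonide 18 (not isolated)
Conditions: O3, CH2Cl2, −78 °C; then Me2S, −78 °C to rt
Reagents that add atoms: ozone, [O-][O+]=O
Why: Ozonolysis of the tetrasubstituted alkene with reductive work-up; the methyl center is untouched and the β-keto ester center is removed in the next step.

**Step 12**
Reactants: 19 methyl (1S,5R)-5-methyl-2-oxocyclopentane-1-carboxylate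
Product: 20 methyl (5R)-5-methyl-2-{[(trifluoromethyl)sulfonyl]oxy}cyclopent-1-ene-1-carboxylate
Conditions: Tf2O, iPr2NEt, CH2Cl2, −78 °C
Reagents that add atoms: trifluoromethanesulfonic anhydride, O=S(=O)(OS(=O)(=O)C(F)(F)F)C(F)(F)F
Why: O-triflation of the β-keto ester enol gives the conjugated enol triflate regiospecifically.

**Step 13**
Reactants: 20 methyl (5R)-5-methyl-2-{[(trifluoromethyl)sulfonyl]oxy}cyclopent-1-ene-1-carboxylate
Product: 21 (3R)-2-(hydroxymethyl)-3-methylcyclopent-1-en-1-yl trifluoromethanesulfonate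
Conditions: iBu2AlH (2.5 equiv), CH2Cl2, −78 °C; Rochelle salt work-up
Reagents that add atoms: none
Why: 1,2-Reduction of the ester by the aluminium hydride; vinyl triflates tolerate it at −78 °C.

**Step 14**
Reactants: 21 (3R)-2-(hydroxymethyl)-3-methylcyclopent-1-en-1-yl trifluoromethanesulfonate
Product: 22 (4R)-4-methyl-3,4,5,6-tetrahydro-1H-cyclopenta[c]furan-1-one
Conditions: Pd(PPh3)4 (5 mol %), CO (1 atm), Bu3N, LiCl, MeCN, 65 °C
Reagents that add atoms: carbon monoxide, [C-]#[O+]
Why: Carbonylative lactonization: oxidative addition of zerovalent palladium into the vinyl triflate, CO insertion and intramolecular alcoholysis close the butenolide.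

**Step 15**
Reactants: 22 (4R)-4-methyl-3,4,5,6-tetrahydro-1H-cyclopenta[c]furan-1-one
Product: 23 (3aR,4R,6aS)-4-methylhexahydro-1H-cyclopenta[c]furan-1-one
Conditions: H2 (4 atm), Rh/Al2O3, EtOAc, rt
Reagents that add atoms: none
Why: Heterogeneous syn-hydrogenation of the tetrasubstituted butenolide from the face opposite the C4 methyl sets C1 and C5 with all three ring hydrogens cis, and the cis-fused γ-lactone locks both centers.

**Step 16**
Reactants: 23 (3aR,4R,6aS)-4-methylhexahydro-1H-cyclopenta[c]furan-1-one
Product: 24 (1S,2R,3R)-2-(hydroxymethyl)-N-methoxy-N,3-dimethylcyclopentane-1-carboxamide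
Conditions: MeNHOMe·HCl, iPrMgCl, THF, −20 °C to 0 °C; used at once
Reagents that add atoms: N,O-dimethylhydroxylamine hydrochloride, CNOC.Cl
Why: Aminolysis of the lactone by the magnesium amide (Weinreb amide formation) touches no stereocenter; the product is carried on directly to avoid relactonization.

**Step 17**
Reactants: 24 (1S,2R,3R)-2-(hydroxymethyl)-N-methoxy-N,3-dimethylcyclopentane-1-carboxamide
Product: 25 (1S,2R,3R)-2-(iodomethyl)-N-methoxy-N,3-dimethylcyclopentane-1-carboxamide
Conditions: I2, PPh3, imidazole, CH2Cl2, 0 °C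
Reagents that add atoms: iodine, II
Why: Appel-type iodination of the primary alcohol by SN2 at CH2.

**Step 18**
Reactants: 26 3-methylbutan-2-one
Product: 28 3-methylbut-1-en-2-yl trifluoromethanesulfonate, via lithium enolate 27 (not isolated)
Conditions: LiN(iPr)2, THF, −78 °C; then PhNTf2, −78 °C to 0 °C
Reagents that add atoms: N-phenylbis(trifluoromethanesulfonimide), O=S(=O)(N(c1ccccc1)S(=O)(=O)C(F)(F)F)C(F)(F)F
Why: Kinetic deprotonation at the methyl group and O-triflation give the less substituted enol triflate.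

**Step 19**
Reactants: 25 (1S,2R,3R)-2-(iodomethyl)-N-methoxy-N,3-dimethylcyclopentane-1-carboxamide; 28 3-methylbut-1-en-2-yl trifluoromethanesulfonate
Product: 30 (1S,2R,3R)-N-methoxy-N,3-dimethyl-2-(3-methyl-2-methylidenebutyl)cyclopentane-1-carboxamide, via alkylzinc iodide 29 (not isolated)
Conditions: Zn, LiCl, THF, 40 °C; then 28, PdCl2(dppf) (5 mol %), THF, 50 °C
Reagents that add atoms: none
Why: Zinc insertion into the primary iodide followed by Negishi sp3–sp2 coupling; the alkylzinc tolerates the Weinreb amide and the stereocenters are not at the reacting carbon.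

**Step 20**
Reactants: 30 (1S,2R,3R)-N-methoxy-N,3-dimethyl-2-(3-methyl-2-methylidenebutyl)cyclopentane-1-carboxamide
Product: 31 1-[(1S,2R,3R)-3-methyl-2-(3-methyl-2-methylidenebutyl)cyclopentyl]but-3-en-1-one
Conditions: CH2=CHCH2MgBr, THF, −78 °C; aq. NH4Cl at −78 °C
Reagents that add atoms: allylmagnesium bromide, C=CC[Mg]Br
Why: Weinreb ketone synthesis: the chelated tetrahedral intermediate stops at mono-addition, and the cold quench avoids conjugation of the β,γ-enone and epimerization at C1.

**Step 21**
Reactants: 31 1-[(1S,2R,3R)-3-methyl-2-(3-methyl-2-methylidenebutyl)cyclopentyl]but-3-en-1-one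
Product: 32 (3R,3aR,8aS)-3-methyl-5-(propan-2-yl)-2,3,3a,4,7,8a-hexahydroazulen-8(1H)-one
Conditions: second-generation Grubbs catalyst (5–10 mol %), 1,4-benzoquinone (10 mol %), PhMe, 80 °C, 2 mM
Reagents that add atoms: none
Why: Ring-closing metathesis of the monosubstituted and the 1,1-disubstituted alkene forms the trisubstituted C7=C8 bond of the cis-fused cycloheptenone, with benzoquinone suppressing ruthenium hydride alkene migration.

**Step 22**
Reactants: 32 (3R,3aR,8aS)-3-methyl-5-(propan-2-yl)-2,3,3a,4,7,8a-hexahydroazulen-8(1H)-one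
Product: 34 (3R,3aR,8aS)-3-methyl-5-(propan-2-yl)-1,2,3,3a,4,8a-hexahydroazulen-8-yl trifluoromethanesulfonate, via potassium dienolate 33 (not isolated)
Conditions: KN(SiMe3)2, THF, −78 °C; then PhNTf2, −78 °C to 0 °C
Reagents that add atoms: N-phenylbis(trifluoromethanesulfonimide), O=S(=O)(N(c1ccccc1)S(=O)(=O)C(F)(F)F)C(F)(F)F
Why: C9 is doubly activated (α to C=O and allylic), so the linear dienolate forms in preference to deprotonation at the C1 methine and O-triflation gives the conjugated dienyl triflate with the ring-fusion center intact.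

**Step 23**
Reactants: 34 (3R,3aR,8aS)-3-methyl-5-(propan-2-yl)-1,2,3,3a,4,8a-hexahydroazulen-8-yl trifluoromethanesulfonate
Product: 35 (3R,3aR,8aS)-3-methyl-5-(propan-2-yl)-1,2,3,3a,4,8a-hexahydroazulene-8-carboxylic acid [(1S,4R,5R)-guaia-7,9-dien-14-oic acid]
Conditions: Pd(OAc)2 (5 mol %), dppf, CO (1 atm), KOAc, DMF/H2O, 60 °C; then aq. HCl
Reagents that add atoms: carbon monoxide, [C-]#[O+]; water, O
Why: Palladium-catalysed hydroxycarbonylation of the dienyl triflate (acyl-palladium captured by acetate, then hydrolysis) gives the dienoic acid without touching a stereocenter.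

**Step 24**
Reactants: 14 (4aR,6S,7S,7aR)-6-hydroxy-4-methylidenehexahydro-1H-spiro[cyclopenta[c]pyran-7,2'-oxiran]-1-one; 35 (3R,3aR,8aS)-3-methyl-5-(propan-2-yl)-1,2,3,3a,4,8a-hexahydroazulene-8-carboxylic acid
Product: 36 nardostachysin
Conditions: Ti(OiPr)4 (1.5 equiv), CH2Cl2, rt; aq. tartaric acid work-up
Reagents that add atoms: none
Why: Titanium-mediated opening of the 2,3-epoxy alcohol by the carboxylic acid at the primary carbon C10 (C-3 opening through the titanium chelate) forms the ester and the tertiary alcohol; no bond at C7 or C8 is broken, so both configurations are kept.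

**Compound list**
1 | methyl 4-oxobutanoate | COC(=O)CCC=O | starting material
2 | methyl 3-formylbut-3-enoate | COC(=O)CC(=C)C=O | intermediate
3 | diisopinocampheylborinate of 4 | COC(=O)CC(=C)[C@@H](OB([C@H]1[C@H](C)[C@H]2C[C@@H](C1)C2(C)C)[C@H]1[C@H](C)[C@H]2C[C@@H](C1)C2(C)C)CC=C | intermediate
4 | methyl (4S)-4-hydroxy-3-methylidenehept-6-enoate | COC(=O)CC(=C)[C@@H](O)CC=C | intermediate
5 | methyl (4S)-4-[(tert-butyldimethylsilyl)oxy]-3-methylidenehept-6-enoate | COC(=O)CC(=C)[C@@H](O[Si](C)(C)C(C)(C)C)CC=C | intermediate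
6 | 2-methylidenepropane-1,3-diyl diacetate | CC(=O)OCC(=C)COC(C)=O | starting material
7 | methyl (4S)-8-acetoxy-7-(acetoxymethyl)-4-[(tert-butyldimethylsilyl)oxy]-3-methylideneoct-6-enoate | COC(=O)CC(=C)[C@@H](O[Si](C)(C)C(C)(C)C)CC=C(COC(C)=O)COC(C)=O | intermediate
8 | (4S)-4-[(tert-butyldimethylsilyl)oxy]-8-hydroxy-7-(hydroxymethyl)-3-methylideneoct-6-enoic acid | OC(=O)CC(=C)[C@@H](O[Si](C)(C)C(C)(C)C)CC=C(CO)CO | intermediate
9 | (5S,7Z)-5-[(tert-butyldimethylsilyl)oxy]-8-(hydroxymethyl)-4-methylidene-1-oxacyclonon-7-en-2-one | O=C1CC(=C)[C@@H](O[Si](C)(C)C(C)(C)C)C/C=C(/CO)CO1 | intermediate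
10 | (5S,7E)-5-[(tert-butyldimethylsilyl)oxy]-8-(chloromethyl)-4-methylidene-1-oxacyclonon-7-en-2-one | O=C1CC(=C)[C@@H](O[Si](C)(C)C(C)(C)C)C/C=C(/CCl)CO1 | intermediate
11 | tert-butyldimethylsilyl ketene acetal of 10 | CC(C)(C)[Si](C)(C)O/C1=C/C(=C)[C@@H](O[Si](C)(C)C(C)(C)C)C/C=C(/CCl)CO1 | intermediate
12 | tert-butyldimethylsilyl (1R,2R,4S)-4-[(tert-butyldimethylsilyl)oxy]-2-(3-chloroprop-1-en-2-yl)-5-methylidenecyclopentane-1-carboxylate | C=C(CCl)[C@@H]1C[C@H](O[Si](C)(C)C(C)(C)C)C(=C)[C@@H]1C(=O)O[Si](C)(C)C(C)(C)C | intermediate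
13 | (4aR,6S,7aR)-6-hydroxy-4,7-dimethylidenehexahydrocyclopenta[c]pyran-1(3H)-one | C=C1COC(=O)[C@@H]2[C@H]1C[C@H](O)C2=C | intermediate
14 | (4aR,6S,7S,7aR)-6-hydroxy-4-methylidenehexahydro-1H-spiro[cyclopenta[c]pyran-7,2'-oxiran]-1-one | C=C1COC(=O)[C@@H]2[C@H]1C[C@H](O)[C@@]21CO1 | intermediate
15 | (R)-(+)-pulegone | C[C@@H]1CCC(=C(C)C)C(=O)C1 | starting material
16 | (5R)-2-bromo-2-(2-bromopropan-2-yl)-5-methylcyclohexan-1-one | C[C@@H]1CCC(Br)(C(C)(C)Br)C(=O)C1 | intermediate
17 | methyl (1S,5R)-5-methyl-2-(propan-2-ylidene)cyclopentane-1-carboxylate | COC(=O)[C@@H]1C(=C(C)C)CC[C@H]1C | intermediate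
18 | ozonide (spiro-1,2,4-trioxolane) of 17 | COC(=O)[C@@H]1C2(OOC(C)(C)O2)CC[C@H]1C | intermediate
19 | methyl (1S,5R)-5-methyl-2-oxocyclopentane-1-carboxylate | COC(=O)[C@@H]1C(=O)CC[C@H]1C | intermediate
20 | methyl (5R)-5-methyl-2-{[(trifluoromethyl)sulfonyl]oxy}cyclopent-1-ene-1-carboxylate | COC(=O)C1=C(OS(=O)(=O)C(F)(F)F)CC[C@H]1C | intermediate
21 | (3R)-2-(hydroxymethyl)-3-methylcyclopent-1-en-1-yl trifluoromethanesulfonate | OCC1=C(OS(=O)(=O)C(F)(F)F)CC[C@H]1C | intermediate
22 | (4R)-4-methyl-3,4,5,6-tetrahydro-1H-cyclopenta[c]furan-1-one | O=C1OCC2=C1CC[C@H]2C | intermediate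
23 | (3aR,4R,6aS)-4-methylhexahydro-1H-cyclopenta[c]furan-1-one | O=C1OC[C@@H]2[C@H](C)CC[C@H]12 | intermediate
24 | (1S,2R,3R)-2-(hydroxymethyl)-N-methoxy-N,3-dimethylcyclopentane-1-carboxamide | OC[C@@H]1[C@H](C)CC[C@@H]1C(=O)N(C)OC | intermediate
25 | (1S,2R,3R)-2-(iodomethyl)-N-methoxy-N,3-dimethylcyclopentane-1-carboxamide | IC[C@@H]1[C@H](C)CC[C@@H]1C(=O)N(C)OC | intermediate
26 | 3-methylbutan-2-one | CC(=O)C(C)C | starting material
27 | lithium 3-methylbut-1-en-2-olate | [Li]OC(=C)C(C)C | intermediate
28 | 3-methylbut-1-en-2-yl trifluoromethanesulfonate | C=C(OS(=O)(=O)C(F)(F)F)C(C)C | intermediate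
29 | alkylzinc iodide from 25 | I[Zn]C[C@@H]1[C@H](C)CC[C@@H]1C(=O)N(C)OC | intermediate
30 | (1S,2R,3R)-N-methoxy-N,3-dimethyl-2-(3-methyl-2-methylidenebutyl)cyclopentane-1-carboxamide | C=C(C(C)C)C[C@@H]1[C@H](C)CC[C@@H]1C(=O)N(C)OC | intermediate
31 | 1-[(1S,2R,3R)-3-methyl-2-(3-methyl-2-methylidenebutyl)cyclopentyl]but-3-en-1-one | C=C(C(C)C)C[C@@H]1[C@H](C)CC[C@@H]1C(=O)CC=C | intermediate
32 | (3R,3aR,8aS)-3-methyl-5-(propan-2-yl)-2,3,3a,4,7,8a-hexahydroazulen-8(1H)-one | O=C1CC=C(C(C)C)C[C@@H]2[C@H](C)CC[C@H]12 | intermediate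
33 | potassium dienolate of 32 | [K+].[O-]C1=CC=C(C(C)C)C[C@@H]2[C@H](C)CC[C@H]12 | intermediate
34 | (3R,3aR,8aS)-3-methyl-5-(propan-2-yl)-1,2,3,3a,4,8a-hexahydroazulen-8-yl trifluoromethanesulfonate | FC(F)(F)S(=O)(=O)OC1=CC=C(C(C)C)C[C@@H]2[C@H](C)CC[C@H]12 | intermediate
35 | (3R,3aR,8aS)-3-methyl-5-(propan-2-yl)-1,2,3,3a,4,8a-hexahydroazulene-8-carboxylic acid | OC(=O)C1=CC=C(C(C)C)C[C@@H]2[C@H](C)CC[C@H]12 | intermediate
36 | nardostachysin | C=C1COC(=O)[C@@H]2[C@H]1C[C@H](O)[C@@]2(O)COC(=O)C1=CC=C(C(C)C)C[C@@H]2[C@H](C)CC[C@H]12 | target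

**Step count**
Total: 24 steps. Longest linear sequence: 14 steps (15 to 36 through steps 10–17 and 19–24).

**Steps most likely to fail**

Step 8. The boat-type [3,3] shift may be slower than loss of the silyl ketene acetal (desilylation or C-silylation), and the facial bias exerted by C7 may be weak. The fallback sets out from 10. Treatment with LiN(SiMe3)2 in THF/DMPU at −78 °C to 0 °C without silyl chloride lets the lithium enolate alkylate C5 across the ring in the SN2′ sense with loss of chloride (intramolecular enolate allylation). This gives the silyl ether of 13, (4aR,6S,7aR)-6-[(tert-butyldimethylsilyl)oxy]-4,7-dimethylidenehexahydrocyclopenta[c]pyran-1(3H)-one F4, in which the original ring O–CH2 bond is kept as the lactone bond. HF·pyridine in THF then removes the silyl group, and the route is rejoined at 13.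

Step 6. Acyl activation of a medium-ring seco acid may give diolide and oligomers instead of the strained nine-membered ring, and the activated β,γ-unsaturated acid may suffer alkene migration. The fallback sets out from 7 and forms the ring C–O bond by carboxylate alkylation instead. K2CO3 in MeOH at 0 °C removes both acetates to give the diol ester methyl (4S)-4-[(tert-butyldimethylsilyl)oxy]-8-hydroxy-7-(hydroxymethyl)-3-methylideneoct-6-enoate F1. PPh3 and N-chlorosuccinimide convert it into the bis(allylic chloride) methyl (4S)-4-[(tert-butyldimethylsilyl)oxy]-8-chloro-7-(chloromethyl)-3-methylideneoct-6-enoate F2. Me3SnOH in 1,2-dichloroethane at 70 °C cleaves the methyl ester to (4S)-4-[(tert-butyldimethylsilyl)oxy]-8-chloro-7-(chloromethyl)-3-methylideneoct-6-enoic acid F3. Cs2CO3 in DMF at 1 mM then closes the ring through the caesium carboxylate, which can only reach the chloromethyl arm cis to the chain. The route is rejoined at 10, one step later than it was left.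

Step 24. The hindered, conjugated acid may open the titanium-bound epoxide slowly, so that isopropoxide transfer or transesterification of the lactone competes. The fallback sets out from 13. Hydrogen-bond-directed dihydroxylation with OsO4·TMEDA in CH2Cl2 at −78 °C, followed by cleavage of the osmate with aqueous Na2SO3, should add both hydroxyls syn to the 7-OH. This gives the triol (4aR,6S,7S,7aR)-6,7-dihydroxy-7-(hydroxymethyl)-4-methylidenehexahydrocyclopenta[c]pyran-1(3H)-one F5. Yamaguchi esterification with 35 (2,4,6-trichlorobenzoyl chloride, Et3N, then DMAP, PhMe, rt) should acylate only the primary hydroxyl, and the route is rejoined at 36.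

**Further compounds**
F1 | step 6 | methyl (4S)-4-[(tert-butyldimethylsilyl)oxy]-8-hydroxy-7-(hydroxymethyl)-3-methylideneoct-6-enoate | COC(=O)CC(=C)[C@@H](O[Si](C)(C)C(C)(C)C)CC=C(CO)CO
F2 | step 6 | methyl (4S)-4-[(tert-butyldimethylsilyl)oxy]-8-chloro-7-(chloromethyl)-3-methylideneoct-6-enoate | COC(=O)CC(=C)[C@@H](O[Si](C)(C)C(C)(C)C)CC=C(CCl)CCl
F3 | step 6 | (4S)-4-[(tert-butyldimethylsilyl)oxy]-8-chloro-7-(chloromethyl)-3-methylideneoct-6-enoic acid | OC(=O)CC(=C)[C@@H](O[Si](C)(C)C(C)(C)C)CC=C(CCl)CCl
F4 | step 8 | (4aR,6S,7aR)-6-[(tert-butyldimethylsilyl)oxy]-4,7-dimethylidenehexahydrocyclopenta[c]pyran-1(3H)-one | C=C1COC(=O)[C@@H]2[C@H]1C[C@H](O[Si](C)(C)C(C)(C)C)C2=C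
F5 | step 24 | (4aR,6S,7S,7aR)-6,7-dihydroxy-7-(hydroxymethyl)-4-methylidenehexahydrocyclopenta[c]pyran-1(3H)-one | C=C1COC(=O)[C@@H]2[C@H]1C[C@H](O)[C@@]2(O)CO
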